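The decision is which charge waits: the starting material, the coupling partner, or the starting material in the cold.

all flasks: free catalyst 9.8 mM; time 5.0 min

| run | starting material | coupling partner | remark | temperature |
|---|---|---|---|---|
| dawn | 0.098 M (fed, over 4.0 min) | 0.147 M | the addition at −10 °C, then warmed to 20 °C; the feed brings no volume worth counting |  |
| spring | 0.098 M | 0.147 M (in portions, 5, over 4.0 min) | first portion at the start, last at 4.0 min | 20 °C |
| noon | 0.098 M (fed, over 4.0 min) | 0.147 M | all else is in the flask from the start; the feed brings no volume worth counting | 20 °C |
| summer | 0.098 M | 0.147 M (fed, over 4.0 min) | all else is in the flask from the start; the feed brings no volume worth counting | 20 °C |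

    starting material ⇌ dormant form (K1 = 25, k1 = 0.016 s⁻¹, Ea1 = 72.0 kJ mol⁻¹, ΔH1 = −47.0 kJ mol⁻¹)
    intermediate → decomposed reagent (k2 = 0.0023 s⁻¹, Ea2 = 96.0 kJ mol⁻¹)
    starting material + free catalyst ⇌ free catalyst + intermediate (K3 = 1.3, k3 = 2.1 M⁻¹ s⁻¹, Ea3 = 48.0 kJ mol⁻¹, ΔH3 = −3.00 kJ mol⁻¹)
    coupling partner + free catalyst + intermediate → free catalyst + product (k4 = 7.7 M⁻² s⁻¹, Ea4 = 37.0 kJ mol⁻¹)
    free catalyst + product → spent catalyst (k5 = 0.039 M⁻¹ s⁻¹, Ea5 = 52.0 kJ mol⁻¹)
    (constants at 20 °C)

- all constants are for 20 °C and move with temperature by the activation energies and enthalpies

* the flask that comes out highest in amount of product, in percent of the starting material charged, or "all alike" when all lie within 1.5 percentage points (dawn / spring / noon / summer / all alike)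
* product at the end, in percent of the starting material charged, dawn
* product at the end, in percent of the starting material charged, spring
* product at the end, in percent of the starting material charged, noon
* product at the end, in percent of the starting material charged, summer

The first equation is the danger. Starting material passes into dormant form at 0.960 min⁻¹, a half-life of 0.722 min, and the way back is far slower at 0.0384 min⁻¹, so my reckoning counts the dormant form as lost. But free catalyst turns starting material into intermediate at a = 1.23 min⁻¹ and returns it at r = 0.950 min⁻¹, so these two species form one pool with several exits. With [free catalyst] and [coupling partner] held, each step is pseudo-first-order, and coupling takes intermediate at c = 0.666 min⁻¹ at the full charge. Write d for the rate into dormant form and v for decomposition. Following a molecule through its returns gives ac/[a(c+v)+d(c+r+v)], the capture share: the part of the material leaving the pool that leaves as product. At the full charge it is 30.7%, which applies to noon, though the last of noon's feed has just 1.00 min to leave, so noon should land lower.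

Spring and summer have received, averaged over the 4.0 min of addition, half the coupling partner, so I try half of c in the formula and the share becomes 21.1%. But their starting material stands in the flask from the start, and its half-life of 0.722 min toward dormant form is shorter than the 2.00 min that the addition needs to reach that mean, so the first of the material meets less coupling partner than the mean, and I take this share as a high estimate for both flasks. For dawn, I treat the cold as a standstill. The 1.00 min at 20 °C is then 1.38 half-lives, which gives 19.0%. My pick is noon.

The forecast also picks noon, with 17% for dawn, 19.5% for spring, 26% for noon and 18% for summer, on the ground that “a full charge of coupling partner catches the intermediate as it forms”. Its noon figure stands below my share.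

The simulation gives 17.4% for dawn, 17.2% for spring, 23.2% for noon and 16.8% for summer, so noon comes out highest.

Of the material that has left the pool at 5.00 min, noon holds 27.5% as product, against the capture share of 30.7%. Summer holds 18.0%, against 21.1%. The neighbouring flask is summer with 5.90 mM of free catalyst. There a, r and c fall with the catalyst while d and v stay, so the same reckoning gives 13.2%. That flask ends with 3.49% starting material, 4.05% intermediate and 11.5% product.

(All constants were drawn at random within sensible limits; the result is computed.)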